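**Retrosynthetic overview**
1. The target comes from its dodecamethyl ether, in which only the ring C hydroxyl between rings D and E is free, by one global O-demethylation at the end.
2. Key disconnection: both biaryl bonds (C–D and C–E) are cut at once. Each joins two carbons that are nucleophilic by nature, so 1,3,5-trimethoxybenzene is polarity-inverted into an aryl cation equivalent (an aryllead triacetate made in the flask). This is delivered to the two ortho carbons of the ring C phenol.
3. The A–O–B–O–C phenol comes from two rounds of Ullmann etherification with a bromobenzaldehyde, each followed by Baeyer–Villiger CHO→OH. The formyl group serves as activator and as masked phenol.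
4. No ring is built, because all five benzene rings are bought. They are joined in the order A+B, then C, then D and E together.

Assumption: the target has no stereocentre and no stereogenic axis, because rings D and E carry identical ortho substituents. It is therefore achiral and no enantiomer has to be selected. Compounds 1, 2, 6 and 10 are catalogue chemicals.

**Route**

Step 1
Reactants: 1 3,5-dimethoxyphenol; 2 2-bromo-3,5-dimethoxybenzaldehyde
Product: 3 2-(3,5-dimethoxyphenoxy)-3,5-dimethoxybenzaldehyde
Conditions: CuI (10 mol %), picolinic acid (20 mol %), K3PO4 (2 equiv), DMSO, 90 °C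
Reagents that add atoms: none
Why: Ullmann-type diaryl ether synthesis in which the ortho-formyl group activates the C–Br bond toward monovalent copper and picolinic acid is a ligand suited to doubly ortho-substituted halides; no stereocentre is formed.

Step 2
Reactants: 3 2-(3,5-dimethoxyphenoxy)-3,5-dimethoxybenzaldehyde
Product: 5 2-(3,5-dimethoxyphenoxy)-3,5-dimethoxyphenol, via aryl formate 4 (not isolated)
Conditions: mCPBA (1.5 equiv), CH2Cl2, 0 °C to rt; then MeOH, Et3N (cat.), rt
Reagents that add atoms: mCPBA (3-chloroperbenzoic acid), O=C(OO)c1cccc(Cl)c1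
Why: Baeyer–Villiger (Dakin-type) oxidation in which the ortho-aryloxy-substituted aryl group migrates in preference to hydride in the Criegee adduct, and the labile formate is methanolysed in the same flask to free exactly the ring B oxygen that must carry ring C.

Step 3
Reactants: 5 2-(3,5-dimethoxyphenoxy)-3,5-dimethoxyphenol; 6 4-bromo-3,5-dimethoxybenzaldehyde
Product: 7 4-[2-(3,5-dimethoxyphenoxy)-3,5-dimethoxyphenoxy]-3,5-dimethoxybenzaldehyde
Conditions: CuI (20 mol %), picolinic acid (40 mol %), K3PO4 (2 equiv), DMSO, 100 °C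
Reagents that add atoms: none
Why: Second Ullmann-type etherification, electronically matched because 5 is an electron-rich phenoxide and the para-formyl group makes the doubly ortho-methoxylated bromide 6 the electron-poor partner.

Step 4
Reactants: 7 4-[2-(3,5-dimethoxyphenoxy)-3,5-dimethoxyphenoxy]-3,5-dimethoxybenzaldehyde
Product: 9 4-[2-(3,5-dimethoxyphenoxy)-3,5-dimethoxyphenoxy]-3,5-dimethoxyphenol, via aryl formate 8 (not isolated)
Conditions: mCPBA (1.5 equiv), CH2Cl2, 0 °C to rt; then MeOH, Et3N (cat.), rt
Reagents that add atoms: mCPBA (3-chloroperbenzoic acid), O=C(OO)c1cccc(Cl)c1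
Why: Baeyer–Villiger oxidation driven by the para-aryloxy donor (as in the 3,4,5-trialkoxybenzaldehyde to phenol conversion), which leaves the single free OH of the molecule on ring C, para to the ether and flanked by the two C–H positions to be arylated.

Step 5
Reactants: 9 4-[2-(3,5-dimethoxyphenoxy)-3,5-dimethoxyphenoxy]-3,5-dimethoxyphenol; 10 1,3,5-trimethoxybenzene
Product: 13 4-[2-(3,5-dimethoxyphenoxy)-3,5-dimethoxyphenoxy]-3,5-dimethoxy-2,6-bis(2,4,6-trimethoxyphenyl)phenol, via 2,4,6-trimethoxyphenyllead triacetate 11 (not isolated), via monoarylated phenol 12 (not isolated)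
Conditions: 10 (2.9 equiv), Pb(OAc)4 (2.6 equiv), CHCl3, rt, dark, 4 h (until no Pb(OAc)4 is left); then 9 (1.0 equiv), pyridine (8 equiv), 40 to 60 °C, 24 h
Reagents that add atoms: none
Why: Pinhey–Barton ortho-arylation of a phenol by ligand coupling at tetravalent lead: electrophilic plumbation turns the nucleophilic ring carbon of 10 into the 2,4,6-trimethoxyphenyl cation equivalent 11, the only free OH of 9 exchanges for acetate on lead and the aryl group passes to the equally nucleophilic ortho carbon with loss of Pb(OAc)2 and rearomatisation, once to 12 and again to 13, a twofold delivery known for 3,5-disubstituted phenols even with hindered aryl groups, while the ether-only rings A and B cannot bind lead and stay untouched; rings D and E are symmetric about the new bonds, so no stereogenic axis arises.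

Step 6
Reactants: 13 4-[2-(3,5-dimethoxyphenoxy)-3,5-dimethoxyphenoxy]-3,5-dimethoxy-2,6-bis(2,4,6-trimethoxyphenyl)phenol
Product: 14 4-[2-(3,5-dihydroxyphenoxy)-3,5-dihydroxyphenoxy]-2,6-bis(2,4,6-trihydroxyphenyl)benzene-1,3,5-triol (target)
Conditions: BBr3 (30 equiv), CH2Cl2, −78 °C to rt, 24 h; then ice/H2O, EtOAc extraction under argon, Sephadex LH-20
Reagents that add atoms: none
Why: Lewis-acid aryl methyl ether cleavage in which bromide attacks only the twelve methyl carbons, so that the two diaryl ether bonds and the two biaryl bonds, which offer no sp3 carbon, survive and hydrolysis frees all thirteen phenols.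

**Compound list**
1 | 3,5-dimethoxyphenol | COc1cc(O)cc(OC)c1 | starting material
2 | 2-bromo-3,5-dimethoxybenzaldehyde | COc1cc(C=O)c(Br)c(OC)c1 | starting material
3 | 2-(3,5-dimethoxyphenoxy)-3,5-dimethoxybenzaldehyde | COc1cc(OC)cc(Oc2c(C=O)cc(OC)cc2OC)c1 | intermediate
4 | 2-(3,5-dimethoxyphenoxy)-3,5-dimethoxyphenyl formate | COc1cc(OC)cc(Oc2c(OC=O)cc(OC)cc2OC)c1 | intermediate
5 | 2-(3,5-dimethoxyphenoxy)-3,5-dimethoxyphenol | COc1cc(OC)cc(Oc2c(O)cc(OC)cc2OC)c1 | intermediate
6 | 4-bromo-3,5-dimethoxybenzaldehyde | COc1cc(C=O)cc(OC)c1Br | starting material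
7 | 4-[2-(3,5-dimethoxyphenoxy)-3,5-dimethoxyphenoxy]-3,5-dimethoxybenzaldehyde | COc1cc(OC)cc(Oc2c(OC)cc(OC)cc2Oc2c(OC)cc(C=O)cc2OC)c1 | intermediate
8 | 4-[2-(3,5-dimethoxyphenoxy)-3,5-dimethoxyphenoxy]-3,5-dimethoxyphenyl formate | COc1cc(OC)cc(Oc2c(OC)cc(OC)cc2Oc2c(OC)cc(OC=O)cc2OC)c1 | intermediate
9 | 4-[2-(3,5-dimethoxyphenoxy)-3,5-dimethoxyphenoxy]-3,5-dimethoxyphenol | COc1cc(OC)cc(Oc2c(OC)cc(OC)cc2Oc2c(OC)cc(O)cc2OC)c1 | intermediate
10 | 1,3,5-trimethoxybenzene | COc1cc(OC)cc(OC)c1 | starting material
11 | 2,4,6-trimethoxyphenyllead triacetate | COc1cc(OC)c([Pb](OC(C)=O)(OC(C)=O)OC(C)=O)c(OC)c1 | intermediate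
12 | 4-[2-(3,5-dimethoxyphenoxy)-3,5-dimethoxyphenoxy]-3,5-dimethoxy-2-(2,4,6-trimethoxyphenyl)phenol | COc1cc(OC)cc(Oc2c(OC)cc(OC)cc2Oc2c(OC)cc(O)c(-c3c(OC)cc(OC)cc3OC)c2OC)c1 | intermediate
13 | 4-[2-(3,5-dimethoxyphenoxy)-3,5-dimethoxyphenoxy]-3,5-dimethoxy-2,6-bis(2,4,6-trimethoxyphenyl)phenol | COc1cc(OC)cc(Oc2c(OC)cc(OC)cc2Oc2c(OC)c(-c3c(OC)cc(OC)cc3OC)c(O)c(-c3c(OC)cc(OC)cc3OC)c2OC)c1 | intermediate
14 | 4-[2-(3,5-dihydroxyphenoxy)-3,5-dihydroxyphenoxy]-2,6-bis(2,4,6-trihydroxyphenyl)benzene-1,3,5-triol (achiral) | Oc1cc(O)cc(Oc2c(O)cc(O)cc2Oc2c(O)c(-c3c(O)cc(O)cc3O)c(O)c(-c3c(O)cc(O)cc3O)c2O)c1 | target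

**Step count**
- Total step count: 6.
- Longest linear sequence: 6 (1 to 14).

**The three steps most likely to fail**

Step 5, the twofold ligand coupling, carries the highest risk. Two tetra-ortho-oxygenated biaryl bonds must form in one flask. The reaction may stall at 12, or the very electron-rich phenol may be oxidised by tetravalent lead. The fallback sets out from 9 and comes back at 13.
- Only the phenoxide ring is iodinated (I2, KI, aqueous NaOH/MeOH, 0 °C; aryl ethers are inert to iodine in base). This gives 4-[2-(3,5-dimethoxyphenoxy)-3,5-dimethoxyphenoxy]-2,6-diiodo-3,5-dimethoxyphenol F1.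
- A twofold Suzuki–Miyaura coupling with commercial 2,4,6-trimethoxyphenylboronic acid then gives 13 (Pd(OAc)2, SPhos, K3PO4, toluene/H2O, 90 °C).

Step 3 is second, because an ortho-aryloxy phenol must meet a bromide flanked by two methoxy groups. Copper catalysis may therefore be slow or end in hydrodebromination. The fallback sets out from 6 (using 10 and 5 as partners) and comes back at 7.
- Halogen exchange (NaI, CuI, N,N'-dimethylethylenediamine, dioxane, 110 °C) gives 4-iodo-3,5-dimethoxybenzaldehyde F2.
- One-pot oxidation and capture (mCPBA, TsOH·H2O, MeCN, 55 °C; then 10) gives (4-formyl-2,6-dimethoxyphenyl)(2,4,6-trimethoxyphenyl)iodonium 4-methylbenzenesulfonate F3.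
- The potassium phenoxide of 5 (t-BuOK, THF/toluene, 40 to 60 °C) is O-arylated without metal by ligand coupling at trivalent iodine. This reaction tolerates ortho substituents on both partners. It transfers the electron-poorer formyl-bearing aryl group, with the trimethoxyphenyl group acting as the spectator, and gives 7.

Step 6 is third. Twelve ethers must all be cleaved, and the thirteenfold phenol is polar, air-sensitive and hard to free from partly methylated congeners. The fallback sets out from 13 and comes back at 14.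
- After the BBr3 treatment the crude phenol is not purified but peracetylated (Ac2O, pyridine, DMAP cat., rt) to the target tridecaacetate F4.
- F4 is stable and is chromatographed on silica, where under-demethylated material separates.
- Acid methanolysis under argon (HCl in MeOH, rt) and evaporation then give clean 14.

**Further compounds**
F1 | step 5 | 4-[2-(3,5-dimethoxyphenoxy)-3,5-dimethoxyphenoxy]-2,6-diiodo-3,5-dimethoxyphenol | COc1cc(OC)cc(Oc2c(OC)cc(OC)cc2Oc2c(OC)c(I)c(O)c(I)c2OC)c1
F2 | step 3 | 4-iodo-3,5-dimethoxybenzaldehyde | COc1cc(C=O)cc(OC)c1I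
F3 | step 3 | (4-formyl-2,6-dimethoxyphenyl)(2,4,6-trimethoxyphenyl)iodonium 4-methylbenzenesulfonate | COc1cc(OC)c([I+]c2c(OC)cc(C=O)cc2OC)c(OC)c1.Cc1ccc(cc1)S(=O)(=O)[O-]
F4 | step 6 | target tridecaacetate | CC(=O)Oc1cc(OC(C)=O)cc(Oc2c(OC(C)=O)cc(OC(C)=O)cc2Oc2c(OC(C)=O)c(-c3c(OC(C)=O)cc(OC(C)=O)cc3OC(C)=O)c(OC(C)=O)c(-c3c(OC(C)=O)cc(OC(C)=O)cc3OC(C)=O)c2OC(C)=O)c1
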